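Ring A is cut at C5–C6, C7–C8 and C4a–C5. The disconnection uses the strict alternation around ring A of oxygen-bearing carbons (C5, C7, C8a) and carbon-bearing ones (C6, C8, C4a): C5–O is read as a ketene carbonyl, C7–O as the oxygen of a siloxyalkyne and C8a–O1 as the enol ether of a dihydropyran. One operation (photochemical Wolff rearrangement, ketene–alkyne [2+2], then 4π opening and 6π closure) joins a dihydropyranyl diazo ketone, which already contains O1–C8a and C4–C4a, to a ring B siloxyalkyne and closes ring A with the chain at C6. The alkyne carries the future ketone as a dioxolane, so only deprotection follows.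

Key step: step 16

Remarks on the chemistry
- Chroman numbering is used for rings A and C (O1, C2 with the gem-dimethyl group, C3, C4, C4a, C5–C8, C8a). The target has no stereocenter, and the only chiral isolated intermediate is racemic lactol 4.
- 5-Bromovanillin has the free hydroxyl on the central oxygen and the methoxy group on the outer one, the reverse of ring B (3'-OH, 4'-OMe, 5'-prenyl). Steps 6 and 7 move the methyl group to the central oxygen.
- The propargylic carbon of the alkyne is kept at the ketone oxidation level as a 1,3-dioxolane and the ring B phenol is a TIPS ether. A silyl-protected carbinol would, after desilylation, give a 5,7-dihydroxy benzylic alcohol that ionises easily to an ortho-quinone methide and would need oxidising on a free phloroglucinol. With the ketal the endgame is fluoride and mild acid only.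
- Ar = 4-methoxy-3-(3-methylbut-2-en-1-yl)-5-(triisopropylsilyloxy)phenyl.

**Fragment A (diazo ketone)**

Step 1
Reactants: 1 δ-valerolactone
Product: 2 5-methylhexane-1,5-diol
Conditions: MeMgBr (2.5 equiv), THF, 0 °C → rt
Reagents that add atoms: methylmagnesium bromide, C[Mg]Br
Why: Double Grignard addition to the lactone (acyl substitution, then addition to the ketone) should give the tertiary carbinol that becomes C2 with its gem-dimethyl group.

Step 2
Reactants: 2 5-methylhexane-1,5-diol
Product: 4 6,6-dimethyltetrahydro-2H-pyran-2-ol, via 5-hydroxy-5-methylhexanal 3 (not isolated)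
Conditions: (COCl)2, DMSO, CH2Cl2, −78 °C; Et3N, −78 °C → rt
Reagents that add atoms: none
Why: Swern oxidation can only oxidise the primary alcohol, and the hydroxy aldehyde should close spontaneously to the six-membered lactol, whose anomeric centre (racemic) becomes sp2 in step 3.

Step 3
Reactants: 4 6,6-dimethyltetrahydro-2H-pyran-2-ol
Product: 6 2,2-dimethyl-3,4-dihydro-2H-pyran, via anomeric mesylate 5 (not isolated)
Conditions: MsCl, Et3N, CH2Cl2, 0 → 40 °C; fractional distillation
Reagents that add atoms: none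
Why: Sulfonylation of the lactol hydroxyl and base-assisted elimination through the oxocarbenium ion is the usual glycal-type dehydration of a lactol to a cyclic enol ether.

Step 4
Reactants: 6 2,2-dimethyl-3,4-dihydro-2H-pyran
Product: 8 1-(6,6-dimethyl-5,6-dihydro-4H-pyran-2-yl)ethan-1-one, via 6-lithio-2,2-dimethyl-3,4-dihydro-2H-pyran 7 (not isolated)
Conditions: t-BuLi, THF/pentane, −78 → 0 °C; MeC(O)N(OMe)Me, −78 → 0 °C
Reagents that add atoms: N-methoxy-N-methylacetamide, CC(=O)N(C)OC
Why: α-Lithiation of a cyclic enol ether at the vinylic carbon next to oxygen followed by Weinreb ketone synthesis should stop at the methyl ketone because the chelated tetrahedral adduct survives until work-up.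

Step 5
Reactants: 8 1-(6,6-dimethyl-5,6-dihydro-4H-pyran-2-yl)ethan-1-one
Product: 10 2-diazo-1-(6,6-dimethyl-5,6-dihydro-4H-pyran-2-yl)ethan-1-one, via trifluoroacetyl diketone 9 (not isolated)
Conditions: LiHMDS, THF, −78 °C; CF3CO2CH2CF3; then 4-acetamidobenzenesulfonyl azide, Et3N, H2O, MeCN, rt
Reagents that add atoms: 4-acetamidobenzenesulfonyl azide, CC(=O)Nc1ccc(cc1)S(=O)(=O)N=[N+]=[N-]
Why: Detrifluoroacetylative diazo transfer (Claisen activation of the kinetic methyl enolate, then Regitz-type transfer with loss of the trifluoroacetyl group) is the established route to α'-diazo derivatives of α,β-unsaturated methyl ketones.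

**Fragment B (siloxyalkyne)**

Step 6
Reactants: 11 5-bromovanillin
Product: 12 3-bromo-4,5-dihydroxybenzaldehyde
Conditions: AlCl3, pyridine, CH2Cl2, reflux; then aq HCl
Reagents that add atoms: none
Why: Lewis-acid-assisted SN2 demethylation by pyridine is selective for a methoxy group ortho to a free phenol, which chelates aluminium, and should leave the aldehyde and the bromide alone.

Step 7
Reactants: 12 3-bromo-4,5-dihydroxybenzaldehyde
Product: 13 3-bromo-5-hydroxy-4-methoxybenzaldehyde
Conditions: MeI (1.05 equiv), Li2CO3, DMF, 40 °C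
Reagents that add atoms: iodomethane, CI
Why: The C4 hydroxyl, para to the formyl group and ortho to bromine, is by far the more acidic, so a weak carbonate base should ionise and methylate only this oxygen (regioselective Williamson etherification), which puts the methyl group on the central oxygen as ring B requires.

Step 8
Reactants: 13 3-bromo-5-hydroxy-4-methoxybenzaldehyde
Product: 14 3-bromo-4-methoxy-5-(triisopropylsilyloxy)benzaldehyde
Conditions: TIPSCl, imidazole, DMF, rt
Reagents that add atoms: triisopropylsilyl chloride, CC(C)[Si](Cl)(C(C)C)C(C)C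
Why: Standard silylation gives an aryl TIPS ether that should survive organolithium reagents, catalytic silyl triflate and carbonate in methanol, and that leaves together with the C7 silyl group in the last step.

Step 9
Reactants: 14 3-bromo-4-methoxy-5-(triisopropylsilyloxy)benzaldehyde
Product: 15 (E)-3-[3-bromo-4-methoxy-5-(triisopropylsilyloxy)phenyl]-N-methoxy-N-methylprop-2-enamide
Conditions: (EtO)2P(O)CH2C(O)N(OMe)Me, NaH, THF, 0 °C → rt
Reagents that add atoms: diethyl [2-(methoxy(methyl)amino)-2-oxoethyl]phosphonate, CCOP(=O)(CC(=O)N(C)OC)OCC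
Why: Horner–Wadsworth–Emmons olefination with a stabilised phosphonate anion should give the E-configured unsaturated Weinreb amide, and the alkene geometry does not matter because the alkene is reduced next.

Step 10
Reactants: 15 (E)-3-[3-bromo-4-methoxy-5-(triisopropylsilyloxy)phenyl]-N-methoxy-N-methylprop-2-enamide
Product: 16 3-[3-bromo-4-methoxy-5-(triisopropylsilyloxy)phenyl]-N-methoxy-N-methylpropanamide
Conditions: H2 (3 atm), RhCl(PPh3)3 (5 mol%), toluene/EtOH, 50 °C
Reagents that add atoms: none
Why: Homogeneous hydrogenation with RhCl(PPh3)3 should saturate the disubstituted conjugated alkene without hydrogenolysis of the aryl bromide or of the N–O bond.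

Step 11
Reactants: 16 3-[3-bromo-4-methoxy-5-(triisopropylsilyloxy)phenyl]-N-methoxy-N-methylpropanamide
Product: 17 3-Ar-N-methoxy-N-methylpropanamide
Conditions: prenylSnBu3, Pd(PPh3)4 (5 mol%), DMF, 100 °C
Reagents that add atoms: tributyl(3-methylbut-2-en-1-yl)stannane, CCCC[Sn](CCCC)(CCCC)CC=C(C)C
Why: Stille coupling of the aryl bromide with a prenylstannane should give the linear prenyl arene, since reductive elimination from the allylpalladium intermediate occurs at the unhindered CH2 terminus.

Step 12
Reactants: 17 3-Ar-N-methoxy-N-methylpropanamide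
Product: 18 5-Ar-1-(trimethylsilyl)pent-1-yn-3-one
Conditions: TMSC≡CH, n-BuLi, THF, −78 °C; then 17, −78 → 0 °C
Reagents that add atoms: ethynyltrimethylsilane, C#C[Si](C)(C)C
Why: Weinreb ketone synthesis with lithium trimethylsilylacetylide should stop at the ynone, and the silyl cap blocks conjugate addition of the released amine here and of the glycol in step 13.

Step 13
Reactants: 18 5-Ar-1-(trimethylsilyl)pent-1-yn-3-one
Product: 19 2-(2-Ar-ethyl)-2-[(trimethylsilyl)ethynyl]-1,3-dioxolane
Conditions: TMSOCH2CH2OTMS, TMSOTf (5 mol%), CH2Cl2, −78 → −20 °C; pyridine quench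
Reagents that add atoms: 1,2-bis(trimethylsilyloxy)ethane, C[Si](C)(C)OCCO[Si](C)(C)C
Why: Silyl-triflate-catalysed acetalisation with the bis-silylated glycol runs under aprotic conditions at low temperature and is driven by formation of hexamethyldisiloxane, so the prenyl alkene and the aryl silyl ether should be spared.

Step 14
Reactants: 19 2-(2-Ar-ethyl)-2-[(trimethylsilyl)ethynyl]-1,3-dioxolane
Product: 20 2-(2-Ar-ethyl)-2-ethynyl-1,3-dioxolane
Conditions: K2CO3 (cat.), MeOH/THF, 0 °C
Reagents that add atoms: none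
Why: Methoxide-mediated protodesilylation of an alkynylsilane is fast at 0 °C, where the hindered aryl TIPS ether and the ketal should persist.

Step 15
Reactants: 20 2-(2-Ar-ethyl)-2-ethynyl-1,3-dioxolane
Product: 23 2-(2-Ar-ethyl)-2-[(triisopropylsilyloxy)ethynyl]-1,3-dioxolane, via lithium acetylide 21 (not isolated), via lithium ynolate 22 (not isolated)
Conditions: n-BuLi, THF, −78 °C; t-BuOOLi (from t-BuOOH and LiHMDS), −78 → −10 °C; TIPSOTf, −78 → 0 °C
Reagents that add atoms: tert-butyl hydroperoxide (as its lithium salt), CC(C)(C)OO; triisopropylsilyl trifluoromethanesulfonate, CC(C)[Si](OS(=O)(=O)C(F)(F)F)(C(C)C)C(C)C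
Why: Electrophilic oxygenation of a lithium acetylide by lithium tert-butyl peroxide gives the lithium ynolate, which the bulky silyl triflate traps on oxygen, a known one-flask route to functionalised triisopropylsiloxyalkynes.

**Union and completion**

Step 16
Reactants: 10 2-diazo-1-(6,6-dimethyl-5,6-dihydro-4H-pyran-2-yl)ethan-1-one; 23 2-(2-Ar-ethyl)-2-[(triisopropylsilyloxy)ethynyl]-1,3-dioxolane
Product: 28 6-[2-(2-Ar-ethyl)-1,3-dioxolan-2-yl]-2,2-dimethyl-7-(triisopropylsilyloxy)chroman-5-ol, via vinylketene 24 (not isolated), via vinylcyclobutenone 25 (not isolated), via dienylketene 26 (not isolated), via cyclohexadienone 27 (not isolated)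
Conditions: hν (>300 nm, Pyrex, medium-pressure Hg lamp), 10 (1.3 equiv, in portions), degassed toluene, rt; then 90 °C
Reagents that add atoms: none
Why: Proposed new method: light above 300 nm expels N2 from 10 and the dihydropyranyl group shifts to the diazo carbon (Wolff rearrangement) to give vinylketene 24, whose carbonyl carbon is attacked by the dioxolane-bearing carbon of 23 (β to the siloxy oxygen and therefore the nucleophilic alkyne terminus) in a [2+2] cycloaddition that forms C5–C6 and C7–C8 and gives cyclobutenone 25. On heating, 25 opens reversibly by 4π electrocyclic cleavage to dienylketene 26, and the isomer with the ketene carbon and the dihydropyranyl group cis closes ring A by a thermal disrotatory 6π electrocyclisation (C4a–C5) to dienone 27, which enolises to phenol 28. The closest known reaction type is the photochemical Wolff variant of the vinylketene–alkyne (Danheiser) benzannulation of α,β-unsaturated diazo ketones with siloxyalkynes; untested is a vinylketene whose internal alkene carbon carries an enol ether oxygen, which is what supplies the third oxygen of the phloroglucinol ring. No stereocenter is set, because the sp3 C4a of 27 is lost on aromatisation. The step needs regioselectivity in the [2+2], secured by the polarisation of the siloxyalkyne, and chemoselectivity over the prenyl alkene and ring B, secured by the much higher reactivity of the ynol ether towards ketenes and by irradiating only where the diazo ketone absorbs; since O1–C8a and C4–C4a already exist in 10, the chain can only arrive at C6 between the free C5 hydroxyl and the silylated C7 oxygen.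

Step 17
Reactants: 28 6-[2-(2-Ar-ethyl)-1,3-dioxolan-2-yl]-2,2-dimethyl-7-(triisopropylsilyloxy)chroman-5-ol
Product: 30 1-(5,7-dihydroxy-2,2-dimethylchroman-6-yl)-3-[3-hydroxy-4-methoxy-5-(3-methylbut-2-en-1-yl)phenyl]propan-1-one (CNP0408176.0), via triol ketal 29 (not isolated)
Conditions: TBAF, AcOH, THF, 0 °C; then 1 M HCl, rt
Reagents that add atoms: water, O
Why: Fluoride cleaves both aryl silyl ethers and mild aqueous acid then hydrolyses the dioxolane, which the two ortho hydroxyl groups strongly activate, to the hydrogen-bonded aryl ketone under conditions that should leave the prenyl group and the chroman untouched.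

**Compound list**

1 | δ-valerolactone | O=C1CCCCO1 | starting material
2 | 5-methylhexane-1,5-diol | CC(C)(O)CCCCO | intermediate
3 | 5-hydroxy-5-methylhexanal (not isolated) | CC(C)(O)CCCC=O | intermediate
4 | 6,6-dimethyltetrahydro-2H-pyran-2-ol (racemic) | CC1(C)CCCC(O)O1 | intermediate
5 | 6,6-dimethyltetrahydro-2H-pyran-2-yl methanesulfonate (racemic, not isolated) | CC1(C)CCCC(OS(C)(=O)=O)O1 | intermediate
6 | 2,2-dimethyl-3,4-dihydro-2H-pyran | CC1(C)CCC=CO1 | intermediate
7 | 6-lithio-2,2-dimethyl-3,4-dihydro-2H-pyran (not isolated) | [Li]C1=CCCC(C)(C)O1 | intermediate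
8 | 1-(6,6-dimethyl-5,6-dihydro-4H-pyran-2-yl)ethan-1-one | CC(=O)C1=CCCC(C)(C)O1 | intermediate
9 | 1-(6,6-dimethyl-5,6-dihydro-4H-pyran-2-yl)-4,4,4-trifluorobutane-1,3-dione (not isolated) | O=C(CC(=O)C(F)(F)F)C1=CCCC(C)(C)O1 | intermediate
10 | 2-diazo-1-(6,6-dimethyl-5,6-dihydro-4H-pyran-2-yl)ethan-1-one | [N-]=[N+]=CC(=O)C1=CCCC(C)(C)O1 | intermediate
11 | 5-bromovanillin (3-bromo-4-hydroxy-5-methoxybenzaldehyde) | COc1cc(C=O)cc(Br)c1O | starting material
12 | 3-bromo-4,5-dihydroxybenzaldehyde | O=Cc1cc(O)c(O)c(Br)c1 | intermediate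
13 | 3-bromo-5-hydroxy-4-methoxybenzaldehyde | COc1c(O)cc(C=O)cc1Br | intermediate
14 | 3-bromo-4-methoxy-5-(triisopropylsilyloxy)benzaldehyde | COc1c(O[Si](C(C)C)(C(C)C)C(C)C)cc(C=O)cc1Br | intermediate
15 | (E)-3-[3-bromo-4-methoxy-5-(triisopropylsilyloxy)phenyl]-N-methoxy-N-methylprop-2-enamide | COc1c(O[Si](C(C)C)(C(C)C)C(C)C)cc(/C=C/C(=O)N(C)OC)cc1Br | intermediate
16 | 3-[3-bromo-4-methoxy-5-(triisopropylsilyloxy)phenyl]-N-methoxy-N-methylpropanamide | COc1c(O[Si](C(C)C)(C(C)C)C(C)C)cc(CCC(=O)N(C)OC)cc1Br | intermediate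
17 | N-methoxy-3-[4-methoxy-3-(3-methylbut-2-en-1-yl)-5-(triisopropylsilyloxy)phenyl]-N-methylpropanamide | COc1c(O[Si](C(C)C)(C(C)C)C(C)C)cc(CCC(=O)N(C)OC)cc1CC=C(C)C | intermediate
18 | 5-[4-methoxy-3-(3-methylbut-2-en-1-yl)-5-(triisopropylsilyloxy)phenyl]-1-(trimethylsilyl)pent-1-yn-3-one | COc1c(O[Si](C(C)C)(C(C)C)C(C)C)cc(CCC(=O)C#C[Si](C)(C)C)cc1CC=C(C)C | intermediate
19 | 2-{2-[4-methoxy-3-(3-methylbut-2-en-1-yl)-5-(triisopropylsilyloxy)phenyl]ethyl}-2-[(trimethylsilyl)ethynyl]-1,3-dioxolane | COc1c(O[Si](C(C)C)(C(C)C)C(C)C)cc(CCC2(C#C[Si](C)(C)C)OCCO2)cc1CC=C(C)C | intermediate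
20 | 2-ethynyl-2-{2-[4-methoxy-3-(3-methylbut-2-en-1-yl)-5-(triisopropylsilyloxy)phenyl]ethyl}-1,3-dioxolane | COc1c(O[Si](C(C)C)(C(C)C)C(C)C)cc(CCC2(C#C)OCCO2)cc1CC=C(C)C | intermediate
21 | lithium acetylide of 20 (not isolated) | COc1c(O[Si](C(C)C)(C(C)C)C(C)C)cc(CCC2(C#C[Li])OCCO2)cc1CC=C(C)C | intermediate
22 | lithium ynolate from 21 (not isolated) | COc1c(O[Si](C(C)C)(C(C)C)C(C)C)cc(CCC2(C#CO[Li])OCCO2)cc1CC=C(C)C | intermediate
23 | 2-{2-[4-methoxy-3-(3-methylbut-2-en-1-yl)-5-(triisopropylsilyloxy)phenyl]ethyl}-2-[(triisopropylsilyloxy)ethynyl]-1,3-dioxolane (ring B siloxyalkyne) | COc1c(O[Si](C(C)C)(C(C)C)C(C)C)cc(CCC2(C#CO[Si](C(C)C)(C(C)C)C(C)C)OCCO2)cc1CC=C(C)C | intermediate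
24 | (6,6-dimethyl-5,6-dihydro-4H-pyran-2-yl)ketene (not isolated) | O=C=CC1=CCCC(C)(C)O1 | intermediate
25 | 2-[2-(2-Ar-ethyl)-1,3-dioxolan-2-yl]-4-(6,6-dimethyl-5,6-dihydro-4H-pyran-2-yl)-3-(triisopropylsilyloxy)cyclobut-2-en-1-one (racemic, not isolated) | O=C1C(C2(CCc3cc(O[Si](C(C)C)(C(C)C)C(C)C)c(OC)c(CC=C(C)C)c3)OCCO2)=C(O[Si](C(C)C)(C(C)C)C(C)C)C1C4=CCCC(C)(C)O4 | intermediate
26 | 2-[2-(2-Ar-ethyl)-1,3-dioxolan-2-yl]-4-(6,6-dimethyl-5,6-dihydro-4H-pyran-2-yl)-3-(triisopropylsilyloxy)buta-1,3-dien-1-one, ketene carbon and pyranyl group cis across C3=C4 (not isolated) | O=C=C(C1(CCc2cc(O[Si](C(C)C)(C(C)C)C(C)C)c(OC)c(CC=C(C)C)c2)OCCO1)/C(O[Si](C(C)C)(C(C)C)C(C)C)=C\C3=CCCC(C)(C)O3 | intermediate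
27 | 6-[2-(2-Ar-ethyl)-1,3-dioxolan-2-yl]-2,2-dimethyl-7-(triisopropylsilyloxy)-3,4-dihydro-2H-chromen-5(4aH)-one (racemic, not isolated) | O=C1C(C3(CCc4cc(O[Si](C(C)C)(C(C)C)C(C)C)c(OC)c(CC=C(C)C)c4)OCCO3)=C(O[Si](C(C)C)(C(C)C)C(C)C)C=C2OC(C)(C)CCC12 | intermediate
28 | 6-[2-(2-Ar-ethyl)-1,3-dioxolan-2-yl]-2,2-dimethyl-7-(triisopropylsilyloxy)chroman-5-ol | Oc1c(C3(CCc4cc(O[Si](C(C)C)(C(C)C)C(C)C)c(OC)c(CC=C(C)C)c4)OCCO3)c(O[Si](C(C)C)(C(C)C)C(C)C)cc2OC(C)(C)CCc12 | intermediate
29 | 6-(2-{2-[3-hydroxy-4-methoxy-5-(3-methylbut-2-en-1-yl)phenyl]ethyl}-1,3-dioxolan-2-yl)-2,2-dimethylchroman-5,7-diol (not isolated) | Oc1c(C3(CCc4cc(O)c(OC)c(CC=C(C)C)c4)OCCO3)c(O)cc2OC(C)(C)CCc12 | intermediate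
30 | 1-(5,7-dihydroxy-2,2-dimethylchroman-6-yl)-3-[3-hydroxy-4-methoxy-5-(3-methylbut-2-en-1-yl)phenyl]propan-1-one (CNP0408176.0) | COc1c(O)cc(CCC(=O)c2c(O)cc3c(c2O)CCC(C)(C)O3)cc1CC=C(C)C | target

**Step count and risk**

Total: 17 steps. Longest linear sequence: 12 steps (steps 6–17, from 5-bromovanillin); fragment A takes 5 steps (steps 1–5).

Steps most likely to fail:

1. Step 16 (Proposed new method). The electron-rich alkoxy vinylketene may dimerise or be intercepted before the hindered alkyne adds. The excited diazo ketone may follow carbene pathways other than the Wolff shift. The cyclobutenone may open to the unproductive dienylketene isomer and decay before ring closure. Excess ketene may acylate the new phenol.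
 Fallback with known chemistry, setting out from 17 and rejoining the route at 30: ring A would be taken from phloroglucinol. Acid-mediated condensation of phloroglucinol with 2-methylbut-3-en-2-ol (BF3·OEt2, dioxane) would give 2,2-dimethylchroman-5,7-diol F1. MOMCl and i-Pr2NEt would give 5,7-bis(methoxymethoxy)-2,2-dimethylchroman F2. Directed ortho-lithiation (n-BuLi, TMEDA, THF, 0 °C) at C6, between the two MOM ethers, and addition of the aryllithium to Weinreb amide 17 would give 1-[5,7-bis(methoxymethoxy)-2,2-dimethylchroman-6-yl]-3-Ar-propan-1-one F3. TBAF would give the ring B phenol 1-[5,7-bis(methoxymethoxy)-2,2-dimethylchroman-6-yl]-3-[3-hydroxy-4-methoxy-5-(3-methylbut-2-en-1-yl)phenyl]propan-1-one F4, and HCl in methanol at 40 °C would remove the two MOM ethers to give 30.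

2. Step 15. Oxygen transfer from the peroxide to the acetylide may be incomplete. The ynolate may lose alkoxide by opening the dioxolane on warming. The siloxyalkyne may hydrolyse during isolation.
 Fallback, setting out from 20 (as its acetylide 21) and rejoining the route at 22 and then 23: the C–O bond would be made through hypervalent iodine instead of the peroxide. Acetylide 21 would be treated with PhI(OCOPh)2 in THF at −78 °C, where ligand exchange at iodine and loss of iodobenzene should give 2-(2-Ar-ethyl)-1,3-dioxolan-2-ylethynyl benzoate F5. Two equivalents of MeLi at −78 °C would cleave the ester carbonyl and release ynolate 22, which TIPSOTf would silylate to 23 as before.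

3. Step 11. Allyl transfer from tin may lose α/γ selectivity and give the reverse-prenyl isomer. The alkene may migrate into conjugation with the ring. Oxidative addition at the electron-rich, ortho-substituted bromide may be slow.
 Fallback, setting out from 16 and rejoining the route at 17: the prenyl group would be built in two stages without an unsymmetrical allyl transfer. Stille coupling of 16 with allyltributylstannane (Pd(PPh3)4, toluene, 100 °C) would give 3-[3-allyl-4-methoxy-5-(triisopropylsilyloxy)phenyl]-N-methoxy-N-methylpropanamide F6. Cross-metathesis with 2-methylbut-2-ene (second-generation Grubbs catalyst, CH2Cl2, 40 °C) would convert the terminal alkene into the prenyl group of 17.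

**Further compounds**

F1 | step 16 | 2,2-dimethylchroman-5,7-diol | CC1(C)CCc2c(O)cc(O)cc2O1
F2 | step 16 | 5,7-bis(methoxymethoxy)-2,2-dimethylchroman | CC1(C)CCc2c(OCOC)cc(OCOC)cc2O1
F3 | step 16 | 1-[5,7-bis(methoxymethoxy)-2,2-dimethylchroman-6-yl]-3-[4-methoxy-3-(3-methylbut-2-en-1-yl)-5-(triisopropylsilyloxy)phenyl]propan-1-one | CC1(C)CCc2c(OCOC)c(C(=O)CCc3cc(O[Si](C(C)C)(C(C)C)C(C)C)c(OC)c(CC=C(C)C)c3)c(OCOC)cc2O1
F4 | step 16 | 1-[5,7-bis(methoxymethoxy)-2,2-dimethylchroman-6-yl]-3-[3-hydroxy-4-methoxy-5-(3-methylbut-2-en-1-yl)phenyl]propan-1-one | CC1(C)CCc2c(OCOC)c(C(=O)CCc3cc(O)c(OC)c(CC=C(C)C)c3)c(OCOC)cc2O1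
F5 | step 15 | (2-{2-[4-methoxy-3-(3-methylbut-2-en-1-yl)-5-(triisopropylsilyloxy)phenyl]ethyl}-1,3-dioxolan-2-yl)ethynyl benzoate | COc1c(O[Si](C(C)C)(C(C)C)C(C)C)cc(CCC2(C#COC(=O)c3ccccc3)OCCO2)cc1CC=C(C)C
F6 | step 11 | 3-[3-allyl-4-methoxy-5-(triisopropylsilyloxy)phenyl]-N-methoxy-N-methylpropanamide | COc1c(O[Si](C(C)C)(C(C)C)C(C)C)cc(CCC(=O)N(C)OC)cc1CC=C
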